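**Retrosynthetic overview** (ring A = oxygenated benzo ring that becomes the quinone, ring B = central dimethyl ring, ring C = pendant trimethoxyphenyl)
1. Quinone 20 ⇐ oxidative demethylation of naphthol 19 ⇐ isopropyl ether 18 ⇐ aromatisation of aryltetralin 16.
2. Both methyl groups of 16 ⇐ the two oxygenated carbons of aryltetralin lactone 13 (reduction, mesylation, hydride displacement).
3. Ring B of 13 ⇐ intramolecular Friedel–Crafts alkylation of benzylic alcohol 12.
4. 12 ⇐ aldol addition of the enolate of lactone 9 (ring A fragment) to 2,4,5-trimethoxybenzaldehyde 10 (ring C fragment); this is the fragment-joining bond.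
5. 9 ⇐ Stobbe condensation of aldehyde 2 with dimethyl succinate 3. Rings A and C are bought as benzaldehydes; ring B is closed in step 6 and aromatised in step 10; ring A is oxidised to the quinone last.

Assumption: the target has no stereocentre and its SMILES defines no biaryl axis, so no stereocontrol is needed; intermediates 4–17 are racemates or diastereomer mixtures whose sp3 centres are all erased in step 10, so their SMILES carry no stereodescriptors.

**Step 1**
Reactants: 1 2-hydroxy-4,5-dimethoxybenzaldehyde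
Product: 2 2-isopropoxy-4,5-dimethoxybenzaldehyde
Conditions: 2-bromopropane (2.5 equiv), K2CO3 (3 equiv), DMF, 70 °C
Reagents that add atoms: 2-bromopropane CC(C)Br
Why: Williamson ether synthesis on the phenoxide gives an isopropyl ether that survives all later steps but can be cleaved by BCl3 beside methyl ethers, so it marks the oxygen that becomes the C4 carbonyl.

**Step 2**
Reactants: 2 2-isopropoxy-4,5-dimethoxybenzaldehyde; 3 dimethyl succinate
Product: 5 (3E)-4-(2-isopropoxy-4,5-dimethoxyphenyl)-3-(methoxycarbonyl)but-3-enoic acid, via paraconic lactone ester 4 (not isolated)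
Conditions: NaOMe (2.2 equiv), MeOH, reflux; then aq. HCl
Reagents that add atoms: none
Why: Stobbe condensation: aldol addition of the succinate enolate to the non-enolisable aldehyde, lactonisation and irreversible E1cB ring opening give the (E)-half-ester, with no stereocentre formed.

**Step 3**
Reactants: 5 (3E)-4-(2-isopropoxy-4,5-dimethoxyphenyl)-3-(methoxycarbonyl)but-3-enoic acid
Product: 6 4-(2-isopropoxy-4,5-dimethoxyphenyl)-3-(methoxycarbonyl)butanoic acid (racemic)
Conditions: H2 (1 atm), 10% Pd/C, MeOH, rt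
Reagents that add atoms: none
Why: Catalytic hydrogenation saturates the conjugated trisubstituted alkene without touching aryl ethers; the new stereocentre is racemic and is destroyed in step 10.

**Step 4**
Reactants: 6 4-(2-isopropoxy-4,5-dimethoxyphenyl)-3-(methoxycarbonyl)butanoic acid
Product: 9 4-[(2-isopropoxy-4,5-dimethoxyphenyl)methyl]oxolan-2-one (racemic), via potassium carboxylate 7 (not isolated), via hydroxy acid 8 (not isolated)
Conditions: KOH (1.0 equiv), MeOH, 0 °C, evaporate; LiBH4 (2 equiv), THF, 0 → 50 °C; then 2 M HCl, rt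
Reagents that add atoms: none
Why: Chemoselective borohydride reduction of the ester while the acid is masked as its carboxylate, then acid-catalysed lactonisation of the γ-hydroxy acid, gives the β-(arylmethyl)butyrolactone.

**Step 5**
Reactants: 9 4-[(2-isopropoxy-4,5-dimethoxyphenyl)methyl]oxolan-2-one; 10 2,4,5-trimethoxybenzaldehyde
Product: 12 3-[hydroxy(2,4,5-trimethoxyphenyl)methyl]-4-[(2-isopropoxy-4,5-dimethoxyphenyl)methyl]oxolan-2-one (racemic 3,4-trans mixture of carbinol epimers), via lithium lactone enolate 11 (not isolated)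
Conditions: LiN(i-Pr)2 (1.1 equiv), THF, −78 °C; then 10, −78 °C; sat. NH4Cl
Reagents that add atoms: none
Why: Intermolecular directed aldol addition of the preformed lactone enolate to the non-enolisable aldehyde joins the ring A and ring C fragments; the aldehyde adds trans to the β-substituent, and the carbinol centre needs no control because it is ionised in step 6 and erased in step 10.

**Step 6**
Reactants: 12 3-[hydroxy(2,4,5-trimethoxyphenyl)methyl]-4-[(2-isopropoxy-4,5-dimethoxyphenyl)methyl]oxolan-2-one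
Product: 13 5-isopropoxy-7,8-dimethoxy-9-(2,4,5-trimethoxyphenyl)-3a,4,9,9a-tetrahydronaphtho[2,3-c]furan-1(3H)-one (racemic)
Conditions: TFA (10 equiv), CH2Cl2, 0 °C → rt
Reagents that add atoms: none
Why: Intramolecular Friedel–Crafts alkylation: both epimers ionise to the same 2,4,5-trimethoxybenzyl cation, which is captured in a six-membered closure by the only free ring A position ortho to the side chain (activated by its ortho methoxy group); the mainly all-trans stereocentres are removed later.

**Step 7**
Reactants: 13 5-isopropoxy-7,8-dimethoxy-9-(2,4,5-trimethoxyphenyl)-3a,4,9,9a-tetrahydronaphtho[2,3-c]furan-1(3H)-one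
Product: 14 [5-isopropoxy-7,8-dimethoxy-1-(2,4,5-trimethoxyphenyl)-1,2,3,4-tetrahydronaphthalene-2,3-diyl]dimethanol
Conditions: LiAlH4 (2 equiv), THF, 0 °C → rt; H2O, aq. NaOH work-up
Reagents that add atoms: none
Why: Hydride reduction of the lactone gives the 1,4-diol while aryl ethers are inert and no stereocentre is touched.

**Step 8**
Reactants: 14 [5-isopropoxy-7,8-dimethoxy-1-(2,4,5-trimethoxyphenyl)-1,2,3,4-tetrahydronaphthalene-2,3-diyl]dimethanol
Product: 15 [5-isopropoxy-7,8-dimethoxy-1-(2,4,5-trimethoxyphenyl)-1,2,3,4-tetrahydronaphthalene-2,3-diyl]bis(methylene) dimethanesulfonate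
Conditions: MsCl (2.5 equiv), Et3N (3 equiv), CH2Cl2, 0 °C
Reagents that add atoms: methanesulfonyl chloride CS(=O)(=O)Cl
Why: O-Sulfonylation of both primary alcohols with excess reagent at 0 °C is faster than cyclisation of the monomesylate to a tetrahydrofuran.

**Step 9**
Reactants: 15 [5-isopropoxy-7,8-dimethoxy-1-(2,4,5-trimethoxyphenyl)-1,2,3,4-tetrahydronaphthalene-2,3-diyl]bis(methylene) dimethanesulfonate
Product: 16 5-isopropoxy-7,8-dimethoxy-2,3-dimethyl-1-(2,4,5-trimethoxyphenyl)-1,2,3,4-tetrahydronaphthalene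
Conditions: LiEt3BH (5 equiv), THF, 0 °C → rt
Reagents that add atoms: none
Why: SN2 hydride displacement of both primary mesylates by triethylborohydride turns the two former succinate carbons into the methyl groups.

**Step 10**
Reactants: 16 5-isopropoxy-7,8-dimethoxy-2,3-dimethyl-1-(2,4,5-trimethoxyphenyl)-1,2,3,4-tetrahydronaphthalene
Product: 18 5-isopropoxy-7,8-dimethoxy-2,3-dimethyl-1-(2,4,5-trimethoxyphenyl)naphthalene, via dihydronaphthalene 17 (not isolated)
Conditions: DDQ (2.3 equiv), toluene, 80 °C
Reagents that add atoms: none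
Why: DDQ dehydrogenation (hydride abstraction from the doubly benzylic C–H, proton loss, then a second round) is driven by aromatisation and erases all three stereocentres.

**Step 11**
Reactants: 18 5-isopropoxy-7,8-dimethoxy-2,3-dimethyl-1-(2,4,5-trimethoxyphenyl)naphthalene
Product: 19 3,4-dimethoxy-6,7-dimethyl-5-(2,4,5-trimethoxyphenyl)naphthalen-1-ol
Conditions: BCl3 (2 equiv, 1 M in CH2Cl2), CH2Cl2, −78 → 0 °C; then H2O; crude used at once
Reagents that add atoms: none
Why: Lewis-acid ether cleavage: BCl3 dealkylates the secondary isopropyl aryl ether much faster than methyl ethers that have no chelating carbonyl, freeing only the ring A hydroxyl.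

**Step 12**
Reactants: 19 3,4-dimethoxy-6,7-dimethyl-5-(2,4,5-trimethoxyphenyl)naphthalen-1-ol
Product: 20 2-methoxy-6,7-dimethyl-8-(2,4,5-trimethoxyphenyl)naphthalene-1,4-dione (target)
Conditions: PhI(OAc)2 (1.1 equiv), MeCN/H2O 2:1, 0 °C
Reagents that add atoms: water O
Why: Hypervalent-iodine oxidation of a para-methoxy naphthol: water adds at the para methoxy-bearing carbon and the hemiketal loses methanol to give the para-quinone, while the ring C methyl ethers (no free OH) are untouched.

**Compound list**
1 | 2-hydroxy-4,5-dimethoxybenzaldehyde | O=Cc1cc(OC)c(OC)cc1O | starting material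
2 | 2-isopropoxy-4,5-dimethoxybenzaldehyde | O=Cc1cc(OC)c(OC)cc1OC(C)C | intermediate
3 | dimethyl succinate | COC(=O)CCC(=O)OC | starting material
4 | methyl 2-(2-isopropoxy-4,5-dimethoxyphenyl)-5-oxooxolane-3-carboxylate (paraconic lactone ester, not isolated) | COC(=O)C1CC(=O)OC1c1cc(OC)c(OC)cc1OC(C)C | intermediate
5 | (3E)-4-(2-isopropoxy-4,5-dimethoxyphenyl)-3-(methoxycarbonyl)but-3-enoic acid | OC(=O)C/C(C(=O)OC)=C\c1cc(OC)c(OC)cc1OC(C)C | intermediate
6 | 4-(2-isopropoxy-4,5-dimethoxyphenyl)-3-(methoxycarbonyl)butanoic acid (racemic) | OC(=O)CC(C(=O)OC)Cc1cc(OC)c(OC)cc1OC(C)C | intermediate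
7 | potassium 4-(2-isopropoxy-4,5-dimethoxyphenyl)-3-(methoxycarbonyl)butanoate (not isolated) | [K+].[O-]C(=O)CC(C(=O)OC)Cc1cc(OC)c(OC)cc1OC(C)C | intermediate
8 | 3-(hydroxymethyl)-4-(2-isopropoxy-4,5-dimethoxyphenyl)butanoic acid (not isolated) | OC(=O)CC(CO)Cc1cc(OC)c(OC)cc1OC(C)C | intermediate
9 | 4-[(2-isopropoxy-4,5-dimethoxyphenyl)methyl]oxolan-2-one (racemic) | O=C1CC(Cc2cc(OC)c(OC)cc2OC(C)C)CO1 | intermediate
10 | 2,4,5-trimethoxybenzaldehyde | O=Cc1cc(OC)c(OC)cc1OC | starting material
11 | lithium enolate of 9 (not isolated) | [Li+].[O-]C1=CC(Cc2cc(OC)c(OC)cc2OC(C)C)CO1 | intermediate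
12 | 3-[hydroxy(2,4,5-trimethoxyphenyl)methyl]-4-[(2-isopropoxy-4,5-dimethoxyphenyl)methyl]oxolan-2-one (racemic, 3,4-trans, carbinol epimers) | O=C1OCC(Cc2cc(OC)c(OC)cc2OC(C)C)C1C(O)c1cc(OC)c(OC)cc1OC | intermediate
13 | 5-isopropoxy-7,8-dimethoxy-9-(2,4,5-trimethoxyphenyl)-3a,4,9,9a-tetrahydronaphtho[2,3-c]furan-1(3H)-one (racemic) | O=C1OCC2Cc3c(OC(C)C)cc(OC)c(OC)c3C(c3cc(OC)c(OC)cc3OC)C12 | intermediate
14 | [5-isopropoxy-7,8-dimethoxy-1-(2,4,5-trimethoxyphenyl)-1,2,3,4-tetrahydronaphthalene-2,3-diyl]dimethanol (racemic) | OCC1Cc2c(OC(C)C)cc(OC)c(OC)c2C(c2cc(OC)c(OC)cc2OC)C1CO | intermediate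
15 | [5-isopropoxy-7,8-dimethoxy-1-(2,4,5-trimethoxyphenyl)-1,2,3,4-tetrahydronaphthalene-2,3-diyl]bis(methylene) dimethanesulfonate (racemic) | CS(=O)(=O)OCC1Cc2c(OC(C)C)cc(OC)c(OC)c2C(c2cc(OC)c(OC)cc2OC)C1COS(C)(=O)=O | intermediate
16 | 5-isopropoxy-7,8-dimethoxy-2,3-dimethyl-1-(2,4,5-trimethoxyphenyl)-1,2,3,4-tetrahydronaphthalene (racemic) | CC1Cc2c(OC(C)C)cc(OC)c(OC)c2C(c2cc(OC)c(OC)cc2OC)C1C | intermediate
17 | 8-isopropoxy-5,6-dimethoxy-2,3-dimethyl-4-(2,4,5-trimethoxyphenyl)-1,2-dihydronaphthalene (not isolated) | CC1Cc2c(OC(C)C)cc(OC)c(OC)c2C(c2cc(OC)c(OC)cc2OC)=C1C | intermediate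
18 | 5-isopropoxy-7,8-dimethoxy-2,3-dimethyl-1-(2,4,5-trimethoxyphenyl)naphthalene | Cc1cc2c(OC(C)C)cc(OC)c(OC)c2c(-c2cc(OC)c(OC)cc2OC)c1C | intermediate
19 | 3,4-dimethoxy-6,7-dimethyl-5-(2,4,5-trimethoxyphenyl)naphthalen-1-ol | Cc1cc2c(O)cc(OC)c(OC)c2c(-c2cc(OC)c(OC)cc2OC)c1C | intermediate
20 | 2-methoxy-6,7-dimethyl-8-(2,4,5-trimethoxyphenyl)naphthalene-1,4-dione | COC1=CC(=O)c2cc(C)c(C)c(-c3cc(OC)c(OC)cc3OC)c2C1=O | target

**Totals**
Total step count: 12. Longest linear sequence: 12 steps (1 → 20); 3 and 10 are bought and enter at steps 2 and 5.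

**Three steps most likely to fail**

Step 6 (ring B closure). The attacking ring A carbon is activated by only one ortho methoxy group and ends up peri to the new aryl group, so dehydration of 12 to the conjugated arylidene lactone may compete. The fallback sets out from 12 and removes the carbonyl before cyclising. LiAlH4 in THF at 0 °C reduces the lactone to the triol 2-[hydroxy(2,4,5-trimethoxyphenyl)methyl]-3-[(2-isopropoxy-4,5-dimethoxyphenyl)methyl]butane-1,4-diol F1. Treating it with TFA in CH2Cl2 (or catalytic HClO4 in AcOH) ionises the benzylic alcohol. Without a carbonyl, elimination only gives a styrene that reprotonates, and reversible tetrahydrofuran formation funnels into the irreversible Friedel–Crafts closure. The product is diol 14, where the route is rejoined, with step 7 no longer needed.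

Step 10 (DDQ aromatisation). The dimethyltetralin 16 and its product are very electron-rich, so DDQ may over-oxidise the benzylic methyl groups or give coloured charge-transfer by-products. The fallback sets out from 13 and aromatises while the lactone is still in place. DDQ in refluxing toluene gives the arylnaphthalene lactone 5-isopropoxy-7,8-dimethoxy-9-(2,4,5-trimethoxyphenyl)naphtho[2,3-c]furan-1(3H)-one F2. LiAlH4 in THF reduces it to [5-isopropoxy-7,8-dimethoxy-1-(2,4,5-trimethoxyphenyl)naphthalene-2,3-diyl]dimethanol F3. Hydrogenolysis of both naphthylmethyl C–O bonds (H2 3 bar, Pd/C, AcOH, cat. HClO4, rt) then gives 18, where the route is rejoined, bypassing 14–17.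

Step 11 (selective de-isopropylation). BCl3 might also attack one of the vicinal dimethoxy pairs, and naphthol 19 is air-sensitive. The fallback sets out from 18 and skips the free naphthol. Direct oxidative dealkylation with (NH4)2Ce(NO3)6 (2.2 equiv) in MeCN/H2O at 0 °C should oxidise the trialkoxynaphthalene ring, which has a lower oxidation potential than the twisted trimethoxyphenyl ring. The para isopropoxy and methoxy groups are expelled and the quinone oxygens come from water. This gives target 20 directly and makes no new compound (none F0).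

**Further compounds**
F1 | step 6 | 2-[hydroxy(2,4,5-trimethoxyphenyl)methyl]-3-[(2-isopropoxy-4,5-dimethoxyphenyl)methyl]butane-1,4-diol | OCC(Cc1cc(OC)c(OC)cc1OC(C)C)C(CO)C(O)c1cc(OC)c(OC)cc1OC
F2 | step 10 | 5-isopropoxy-7,8-dimethoxy-9-(2,4,5-trimethoxyphenyl)naphtho[2,3-c]furan-1(3H)-one | O=C1OCc2cc3c(OC(C)C)cc(OC)c(OC)c3c(-c3cc(OC)c(OC)cc3OC)c12
F3 | step 10 | [5-isopropoxy-7,8-dimethoxy-1-(2,4,5-trimethoxyphenyl)naphthalene-2,3-diyl]dimethanol | OCc1cc2c(OC(C)C)cc(OC)c(OC)c2c(-c2cc(OC)c(OC)cc2OC)c1CO
F0 | step 11 | none | none
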